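Ring B (the cycloheptene C1, C5, C6, C7, C8, C9, C10) is cut at C5–C6 and C7–C8. This frees C6–C7 as the vinyl group of a 2-substituted butadiene whose other carbons are C11, C12 and C13. The sequence sp2 C5, CH2, CH bearing a C(=CH2)CH2O unit, carbinol C8 is the pattern left by a diene 1,2-difunctionalisation. In one operation an enol triflate at C5 carbopalladates the diene, the π-allylpalladium is converted into an allylindium, and this adds to the C8 aldehyde. The result is a [5+2] annulation that sets C7 and C8 from C10. The precursor is the ring A/δ-lactone triflate carrying the aryl group and a 4-oxobutan-2-yl chain.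

Key step: step 14

Locants (guaiane numbering):
- Ring A = C1–C5. C2 carries OAc. C4 carries CH3-15 and the δ-lactone oxygen.
- Ring B = C1, C5–C10, with CH3-14 on C10.
- γ-Lactone = C7, C8, O, C12, C11, with C13 as the exocyclic CH2.
- Ring C (δ-lactone) = C4, O, C1′(=O), C2′(aryl), C3′, C3.
- C1″ = benzylic stereocentre of the side chain.
- Ar1 = 4-(TBDPSOCH2)-3-[(R)-5-(TBSO)pentan-2-yl]phenyl.

Assumption: the sense of induction of the iridium ligand (step 4) is taken from the usual empirical models. If it is opposite, the equally available antipode of that reagent is used. Both antipodes of the chiral oxaziridine (step 9) are equally available, and the route is written for the one that gives 4S.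

Step 1
Reactants: 1 6-bromophthalide; 2 (3-bromopropoxy)(tert-butyl)dimethylsilane
Product: 4 1-[5-bromo-2-(hydroxymethyl)phenyl]-4-(tert-butyldimethylsilyloxy)butan-1-one (in equilibrium with its lactol), via Grignard reagent 3 (not isolated)
Conditions: 2, Mg, THF, 40 °C; then 1, THF, −78 °C; H2O
Reagents that add atoms: none
Why: Mono-addition of a Grignard reagent to a lactone, in which the magnesium lactolate survives at −78 °C so that the ketone is released only on work-up and the aryl bromide does not exchange.

Step 2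
Reactants: 4 hydroxy ketone
Product: 5 1-[5-bromo-2-(tert-butyldiphenylsilyloxymethyl)phenyl]-4-(tert-butyldimethylsilyloxy)butan-1-one
Conditions: TBDPSCl, imidazole, DMF, rt
Reagents that add atoms: tert-butyl(chloro)diphenylsilane, CC(C)(C)[Si](Cl)(c1ccccc1)c1ccccc1
Why: Silyl ether protection of the primary benzylic alcohol of the open tautomer drains the lactol equilibrium.

Step 3
Reactants: 5 aryl ketone
Product: 6 4-bromo-1-(tert-butyldiphenylsilyloxymethyl)-2-[5-(tert-butyldimethylsilyloxy)pent-1-en-2-yl]benzene
Conditions: MePPh3Br, KOt-Bu, THF, 0 °C to rt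
Reagents that add atoms: methyltriphenylphosphonium bromide, C[P+](c1ccccc1)(c1ccccc1)c1ccccc1.[Br-]
Why: Wittig methylenation of an aryl alkyl ketone, which tolerates both silyl ethers and the aryl bromide.

Step 4
Reactants: 6 1,1-disubstituted olefin
Product: 7 aryl bromide Ar1–Br, (1″R)
Conditions: [Ir(cod)(ThrePHOX)][B(3,5-(CF3)2C6H3)4] (1 mol %), H2 (1 bar), CH2Cl2, 0 °C
Reagents that add atoms: none
Why: Iridium-catalysed asymmetric hydrogenation of an unfunctionalised α-alkylstyrene-type olefin, in which the chiral N,P ligand distinguishes the aryl from the alkyl flank, sets C1″ as R and leaves the C–Br bond untouched.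

Step 5
Reactants: 8 tert-butyldimethyl(prop-2-yn-1-yloxy)silane; 9 ethylene
Product: 10 2-(tert-butyldimethylsilyloxymethyl)buta-1,3-diene
Conditions: RuCl2(=CHPh)(H2IMes)(PCy3) (second-generation Grubbs catalyst, 3 mol %), ethylene (1 atm), CH2Cl2, rt
Reagents that add atoms: none
Why: Enyne cross-metathesis of a terminal propargylic ether with ethylene gives the 2-substituted 1,3-diene directly.

Step 6
Reactants: 11 cyclopentane-1,3-dione; 12 (E)-crotonaldehyde
Product: 13 2-[(2S)-4-oxobutan-2-yl]cyclopentane-1,3-dione, (10S)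
Conditions: (R)-2-[diphenyl(trimethylsilyloxy)methyl]pyrrolidine (10 mol %), PhCO2H (10 mol %), CH2Cl2, 0 °C
Reagents that add atoms: none
Why: Iminium-catalysed asymmetric Michael addition of a cyclic 1,3-dione to an enal, in which the diphenyl(silyloxy)methyl group of the (R)-catalyst shields one face of the (E)-iminium ion so that C1 attacks the open face and sets C10 as S.

Step 7
Reactants: 13 dione aldehyde
Product: 14 2-[(2S)-4,4-dimethoxybutan-2-yl]-3-methoxycyclopent-2-en-1-one
Conditions: HC(OMe)3, MeOH, TsOH (cat.), rt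
Reagents that add atoms: trimethyl orthoformate, COC(OC)OC
Why: Acid-catalysed acetalisation and vinylogous ester formation occur in one pot, and the symmetry of the dione allows only one enol ether.

Step 8
Reactants: 14 vinylogous ester
Product: 15 2-[(2S)-4,4-dimethoxybutan-2-yl]-3-methoxy-5-methylcyclopent-2-en-1-one (both C4 epimers, of no consequence)
Conditions: LDA, THF, −78 °C; MeI
Reagents that add atoms: iodomethane, CI
Why: Kinetic α′-deprotonation and alkylation of a vinylogous ester (Stork–Danheiser type) puts CH3-15 on C4.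

Step 9
Reactants: 15 α′-methyl vinylogous ester
Product: 16 (5S)-2-[(2S)-4,4-dimethoxybutan-2-yl]-5-hydroxy-3-methoxy-5-methylcyclopent-2-en-1-one, (4S,10S)
Conditions: KHMDS, THF, −78 °C; the (camphorsulfonyl)oxaziridine enantiomer that gives the (4S,10S) product; H2O
Reagents that add atoms: (camphorsulfonyl)oxaziridine (drawn without stereodescriptors), CC1(C)C2CCC13CS(=O)(=O)N4OC34C2
Why: Enolate hydroxylation with an enantiopure N-sulfonyloxaziridine (Davis oxidation) sets the quaternary carbinol C4 by reagent control, independently of the remote C10.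

Step 10
Reactants: 16 tertiary α-ketol
Product: 17 acrylate ester of 16 at O–C4, (4S,10S)
Conditions: acryloyl chloride, Et3N, DMAP (cat.), CH2Cl2, 0 °C
Reagents that add atoms: acryloyl chloride, C=CC(=O)Cl
Why: DMAP-catalysed acylation of the tertiary alcohol installs C1′–C3′ as a tethered Michael acceptor.

Step 11
Reactants: 17 acrylate
Product: 18 ring A/ring C lactone: 2-methoxy-5-oxocyclopent-1-ene cis-fused at C3–C4 to the δ-lactone, (3S,4S,10S)
Conditions: KOt-Bu (20 mol %), THF, −20 to 0 °C
Reagents that add atoms: none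
Why: With the α′ position quaternary the base removes the γ-proton at C3, and the extended enolate closes ring C by an intramolecular Michael addition (6-endo-trig), the tether from O–C4 forcing the new C3–C3′ bond cis to that oxygen.

Step 12
Reactants: 18 δ-lactone; 7 aryl bromide Ar1–Br
Product: 19 2′-aryl lactone, (3S,4S,10S,2′R,1″R)
Conditions: LiHMDS (2.3 equiv), Pd(dba)2 (5 mol %), P(t-Bu)3 (10 mol %), toluene, rt; H2O
Reagents that add atoms: none
Why: Palladium-catalysed α-arylation of a lactone enolate (Buchwald–Hartwig type) joins the two halves, and protonation of the product enolate from the convex face puts the aryl group equatorial, which is also the thermodynamic C2′ epimer.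

Step 13
Reactants: 19 aryl lactone
Product: 21 β-triflyloxy enone aldehyde (C5–OTf, C2=O, C8HO), (3R,4S,10S,2′R,1″R), via dienyl triflate 20 (not isolated)
Conditions: KHMDS (2.4 equiv), THF, −78 °C; Comins' reagent (1.2 equiv); then 1 M aq HCl, THF, 0 °C
Reagents that add atoms: N-(5-chloropyridin-2-yl)bis(trifluoromethanesulfonimide), FC(F)(F)S(=O)(=O)N(c1ccc(Cl)cn1)S(=O)(=O)C(F)(F)F; water, O
Why: γ-Deprotonation and O-sulfonylation of the vinylogous ester put the triflate on the hindered C5 oxygen, and the acid quench then hydrolyses the enol ether and the acetal, returns any ketene acetal triflate to the lactone and reprotonates C3 and C2′ on the convex face of the cis-fused bicycle.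

Step 14
Reactants: 21 triflate aldehyde; 10 2-(tert-butyldimethylsilyloxymethyl)buta-1,3-diene
Product: 23 hydroazulenone with 8-OH and a 3-(TBSO)prop-1-en-2-yl group on C7, (3R,4S,7R,8S,10S,2′R,1″R), via allylindium species 22 (not isolated)
Conditions: Pd(OAc)2 (10 mol %), P(2-furyl)3 (20 mol %), InI (1.5 equiv), 10 (5 equiv), DMF–THF, 40 °C, slow addition of 21 (5 mM); H2O
Reagents that add atoms: none
Why: Proposed new method: zerovalent palladium inserts into the C5–OTf bond, the cationic alkenylpalladium carbopalladates the monosubstituted vinyl group of 10 at its CH2 terminus (C5–C6) to give the π-allyl complex C7–C11–C13, InI converts this by reductive transmetalation into allylindium 22 and frees the catalyst, and 22 adds through its γ-carbon C7 to the C8 aldehyde (C7–C8). The closest known reaction types are the palladium/indium three-component coupling of aryl or alkenyl halides with allenes and aldehydes, the Heck-type 1,2-difunctionalisation of 1,3-dienes with alkenyl triflates and the InI umpolung of π-allylpalladium complexes; new is a 2-substituted 1,3-diene as the two-carbon link in a ring-forming version. Only ring B is closed, as a formal [5+2] annulation whose last event is a 7-exo-trig carbonyl addition through a chair Zimmerman–Traxler array fused to the nascent cycloheptene. C7 and C8 arise together: the (E)-allylindium, free to equilibrate by 1,3-metal shift, reacts through the chair with C6 and C9 both equatorial, which gives the anti adduct with H7 and H8 trans. The face is relayed from C10, because A(1,3) strain with the C2 carbonyl keeps H10 in the enone plane and CH3-14 pseudoaxial, so that only the chair leading to (7R,8S) is unstrained. The step needs attack at the CH2 of the vinyl group and not at the 1,1-disubstituted terminus (secured by sterics and by keeping C12 as a silyl ether and not as an acrylate), no addition of the alkenylpalladium to the aldehyde and no attack of C7 on the ketone (C6 and C2 are trans on C1=C5), and no β-hydride elimination to a triene (base-free reducing medium, excess diene, high dilution).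

Step 15
Reactants: 23 bis-TBS ether
Product: 24 triol (8-OH, 12-OH, side-chain OH; TBDPS kept)
Conditions: HF·pyridine, pyridine, THF, 0 °C
Reagents that add atoms: none
Why: Fluoride-mediated desilylation removes the two primary TBS ethers much faster than the TBDPS ether.

Step 16
Reactants: 24 triol
Product: 26 trans-fused α-methylene-γ-butyrolactone enone, via lactol 25 (not isolated)
Conditions: MnO2 (activated, excess), CH2Cl2, rt
Reagents that add atoms: none
Why: MnO2 oxidises only the allylic C12 alcohol, the enal closes with 8-OH to the lactol and this allylic hemiacetal is oxidised on to the lactone, while the aliphatic primary alcohol and the silylated benzylic position are left alone.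

Step 17
Reactants: 26 enone
Product: 27 (2R)-allylic alcohol
Conditions: NaBH4, CeCl3·7H2O, MeOH, −78 °C
Reagents that add atoms: none
Why: Luche 1,2-reduction, in which hydride comes from the convex face of the ring A/ring C bicycle, opposite to ring C and to the pseudoaxial CH3-14, so that 2-OH ends up cis to C3–C3′; both lactones survive.

Step 18
Reactants: 27 diol (2-OH and side-chain OH)
Product: 28 diacetate (TBDPS ether)
Conditions: Ac2O, pyridine, DMAP (cat.), CH2Cl2, rt
Reagents that add atoms: acetic anhydride, CC(=O)OC(C)=O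
Why: DMAP-catalysed acetylation installs both acetates of the target in one step.

Step 19
Reactants: 28 TBDPS ether
Product: 29 CNP0205574.1 (target)
Conditions: HF·pyridine, THF, rt
Reagents that add atoms: none
Why: Mildly acidic fluoride desilylation frees the benzylic alcohol without touching the acetates, the allylic esters or the α-methylene lactone.

Compound list
1 | 6-bromophthalide | O=C1OCc2ccc(Br)cc12 | starting material
2 | (3-bromopropoxy)(tert-butyl)dimethylsilane | BrCCCO[Si](C)(C)C(C)(C)C | starting material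
3 | [3-(tert-butyldimethylsilyloxy)propyl]magnesium bromide | Br[Mg]CCCO[Si](C)(C)C(C)(C)C | intermediate
4 | 1-[5-bromo-2-(hydroxymethyl)phenyl]-4-(tert-butyldimethylsilyloxy)butan-1-one | O=C(CCCO[Si](C)(C)C(C)(C)C)c1cc(Br)ccc1CO | intermediate
5 | TBDPS ether of 4 | O=C(CCCO[Si](C)(C)C(C)(C)C)c1cc(Br)ccc1CO[Si](c1ccccc1)(c1ccccc1)C(C)(C)C | intermediate
6 | 1,1-disubstituted olefin | C=C(CCCO[Si](C)(C)C(C)(C)C)c1cc(Br)ccc1CO[Si](c1ccccc1)(c1ccccc1)C(C)(C)C | intermediate
7 | aryl bromide Ar1–Br, (1″R) | Brc1ccc(CO[Si](c2ccccc2)(c2ccccc2)C(C)(C)C)c([C@H](C)CCCO[Si](C)(C)C(C)(C)C)c1 | intermediate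
8 | tert-butyldimethyl(prop-2-yn-1-yloxy)silane | C#CCO[Si](C)(C)C(C)(C)C | starting material
9 | ethylene | C=C | starting material
10 | 2-(tert-butyldimethylsilyloxymethyl)buta-1,3-diene | C=CC(=C)CO[Si](C)(C)C(C)(C)C | intermediate
11 | cyclopentane-1,3-dione | O=C1CCC(=O)C1 | starting material
12 | (E)-crotonaldehyde | C/C=C/C=O | starting material
13 | 2-[(2S)-4-oxobutan-2-yl]cyclopentane-1,3-dione | O=CC[C@H](C)C1C(=O)CCC1=O | intermediate
14 | acetal vinylogous ester, (10S) | COC(OC)C[C@H](C)C1=C(OC)CCC1=O | intermediate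
15 | α′-methyl vinylogous ester, (10S), C4 epimers | COC(OC)C[C@H](C)C1=C(OC)CC(C)C1=O | intermediate
16 | tertiary α-ketol, (4S,10S) | COC(OC)C[C@H](C)C1=C(OC)C[C@](C)(O)C1=O | intermediate
17 | acrylate of 16, (4S,10S) | COC(OC)C[C@H](C)C1=C(OC)C[C@](C)(OC(=O)C=C)C1=O | intermediate
18 | ring A/ring C lactone, (3S,4S,10S) | COC(OC)C[C@H](C)C1=C(OC)[C@@H]2CCC(=O)O[C@]2(C)C1=O | intermediate
19 | 2′-aryl lactone, (3S,4S,10S,2′R,1″R) | COC(OC)C[C@H](C)C1=C(OC)[C@@H]2C[C@H](c3ccc(CO[Si](c4ccccc4)(c4ccccc4)C(C)(C)C)c([C@H](C)CCCO[Si](C)(C)C(C)(C)C)c3)C(=O)O[C@]2(C)C1=O | intermediate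
20 | dienyl triflate (C5–OTf, C2–OMe cyclopentadiene) | COC(OC)C[C@H](C)C1=C(OS(=O)(=O)C(F)(F)F)[C@@]2(C)OC(=O)[C@@H](c3ccc(CO[Si](c4ccccc4)(c4ccccc4)C(C)(C)C)c([C@H](C)CCCO[Si](C)(C)C(C)(C)C)c3)CC2=C1OC | intermediate
21 | β-triflyloxy enone aldehyde | O=CC[C@H](C)C1=C(OS(=O)(=O)C(F)(F)F)[C@@]2(C)OC(=O)[C@@H](c3ccc(CO[Si](c4ccccc4)(c4ccccc4)C(C)(C)C)c([C@H](C)CCCO[Si](C)(C)C(C)(C)C)c3)C[C@H]2C1=O | intermediate
22 | (E)-allylindium iodide triflate | O=CC[C@H](C)C1=C(C/C=C(/C[In](I)OS(=O)(=O)C(F)(F)F)CO[Si](C)(C)C(C)(C)C)[C@@]2(C)OC(=O)[C@@H](c3ccc(CO[Si](c4ccccc4)(c4ccccc4)C(C)(C)C)c([C@H](C)CCCO[Si](C)(C)C(C)(C)C)c3)C[C@H]2C1=O | intermediate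
23 | hydroazulenone homoallylic alcohol | O[C@H]2C[C@H](C)C3=C(C[C@@H]2C(=C)CO[Si](C)(C)C(C)(C)C)[C@@]1(C)OC(=O)[C@@H](c2ccc(CO[Si](c4ccccc4)(c4ccccc4)C(C)(C)C)c([C@H](C)CCCO[Si](C)(C)C(C)(C)C)c2)C[C@H]1C3=O | intermediate
24 | triol | O[C@H]2C[C@H](C)C3=C(C[C@@H]2C(=C)CO)[C@@]1(C)OC(=O)[C@@H](c2ccc(CO[Si](c4ccccc4)(c4ccccc4)C(C)(C)C)c([C@H](C)CCCO)c2)C[C@H]1C3=O | intermediate
25 | α-methylene lactol | C=C1C(O)O[C@H]2C[C@H](C)C3=C(C[C@H]12)[C@@]1(C)OC(=O)[C@@H](c2ccc(CO[Si](c4ccccc4)(c4ccccc4)C(C)(C)C)c([C@H](C)CCCO)c2)C[C@H]1C3=O | intermediate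
26 | α-methylene lactone enone | C=C1C(=O)O[C@H]2C[C@H](C)C3=C(C[C@H]12)[C@@]1(C)OC(=O)[C@@H](c2ccc(CO[Si](c4ccccc4)(c4ccccc4)C(C)(C)C)c([C@H](C)CCCO)c2)C[C@H]1C3=O | intermediate
27 | (2R)-allylic alcohol | C=C1C(=O)O[C@H]2C[C@H](C)C3=C(C[C@H]12)[C@@]1(C)OC(=O)[C@@H](c2ccc(CO[Si](c4ccccc4)(c4ccccc4)C(C)(C)C)c([C@H](C)CCCO)c2)C[C@H]1[C@H]3O | intermediate
28 | diacetate TBDPS ether | C=C1C(=O)O[C@H]2C[C@H](C)C3=C(C[C@H]12)[C@@]1(C)OC(=O)[C@@H](c2ccc(CO[Si](c4ccccc4)(c4ccccc4)C(C)(C)C)c([C@H](C)CCCOC(C)=O)c2)C[C@H]1[C@H]3OC(C)=O | intermediate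
29 | CNP0205574.1 | C=C1C(=O)O[C@H]2C[C@H](C)C3=C(C[C@H]12)[C@@]1(C)OC(=O)[C@@H](c2ccc(CO)c([C@H](C)CCCOC(C)=O)c2)C[C@H]1[C@H]3OC(C)=O | target

Total steps: 19. Longest linear sequence: 14 steps (steps 6 to 19, from cyclopentane-1,3-dione).

Steps most likely to fail

1. Step 14.
- What may go wrong: loss of the π-allyl complex by β-hydride elimination to a triene, reduction of the alkenylpalladium by InI before the diene inserts, or poor facial selectivity in the ring closure.
- Fallback: it sets out from 21 and 10 and divides the cascade into two known reactions. Heck-type vinylation of the diene with capture of the π-allylpalladium by acetate (Pd2(dba)3, KOAc, DMSO, 50 °C) should give the isolable allylic acetate F1. In a second flask F1 is cyclised by the established umpolung of allylic acetates (Pd(PPh3)4, InI, THF, rt, high dilution), which brings the route back to 23.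

2. Step 11.
- What may go wrong: anionic oligomerisation of the simple acrylate, or a closure too slow to compete with it.
- Fallback: it sets out from 7 and 16 and brings in the aryl group with the acceptor.
 - Bromine–magnesium exchange of 7 (i-PrMgCl·LiCl), transmetalation with ZnCl2 and Negishi coupling with methyl 2-bromoacrylate (Pd(PPh3)4) should give the methyl 2-arylacrylate F2.
 - LiOH hydrolysis gives the 2-arylacrylic acid F3.
 - Yamaguchi esterification of 16 gives the 2-arylacrylate ester F4.
 - The acceptor in F4 does not polymerise, and its Michael adduct is a stabilised benzylic enolate. Catalytic KOt-Bu then closes ring C and returns the route to 19, bypassing 17, 18 and step 12.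

3. Step 12.
- What may go wrong: competing deprotonation at C3, double arylation, or slow reductive elimination at the hindered lactone enolate.

Further compounds
F1 | step 14 | allylic acetate (C13–OAc) aldehyde | O=CC[C@H](C)C1=C(C/C=C(/COC(C)=O)CO[Si](C)(C)C(C)(C)C)[C@@]2(C)OC(=O)[C@@H](c3ccc(CO[Si](c4ccccc4)(c4ccccc4)C(C)(C)C)c([C@H](C)CCCO[Si](C)(C)C(C)(C)C)c3)C[C@H]2C1=O
F2 | step 11 | methyl 2-(Ar1)acrylate | C=C(C(=O)OC)c1ccc(CO[Si](c2ccccc2)(c2ccccc2)C(C)(C)C)c([C@H](C)CCCO[Si](C)(C)C(C)(C)C)c1
F3 | step 11 | 2-(Ar1)acrylic acid | C=C(C(=O)O)c1ccc(CO[Si](c2ccccc2)(c2ccccc2)C(C)(C)C)c([C@H](C)CCCO[Si](C)(C)C(C)(C)C)c1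
F4 | step 11 | 2-(Ar1)acrylate ester of 16 | COC(OC)C[C@H](C)C1=C(OC)C[C@](C)(OC(=O)C(=C)c2ccc(CO[Si](c3ccccc3)(c3ccccc3)C(C)(C)C)c([C@H](C)CCCO[Si](C)(C)C(C)(C)C)c2)C1=O
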